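**Plan**

- Retrosynthesis: cut first the bond from ring carbon C2 of the 1,4-benzodioxane to C4 of the 4-hydroxy-3,5-dimethoxyphenyl ring, which leaves a C2 lactol and free 2,6-dimethoxyphenol. Then take the lactol back to the lactone, open the lactone C2(=O)–O1 bond, trace the aryl–O1 bond back to an aryl–CHO (Baeyer–Villiger), and cut the O4–C3 ether bond (Mitsunobu with a lactate).
- Forward: a salicylaldehyde is etherified with methyl (S)-lactate, the formyl group is turned into OH, lactonisation closes the dioxane ring, DIBAL-H gives the lactol, and the last step joins the two arenes.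
- Enabling feature: C2 sits between ring O1 and the aryl group, so at the lactol level it ionises to an O1-stabilised oxocarbenium ion within the six-membered dioxane ring. The aryl group is the para carbon of 2,6-dimethoxyphenol, whose OH directs para and whose two ortho positions are blocked by OMe, so the phenol is used unprotected and the coupling ends the synthesis.
- Helpers: the formyl group ortho to the phenolic OH is a masked O1 and fixes which catechol oxygen carries CH(CH3) (the one flanked by OMe, para to allyl). The lactone carbonyl is the activating oxidation level at C2 and leaves as water in the key step.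
- Stereochemistry: C3 (R) comes from methyl (S)-lactate by Mitsunobu inversion. C2 (R) is set in the key step by 1,2-induction from the C3 methyl group (aryl trans to methyl), backed by the thermodynamic preference for the trans 2,3-disubstituted ring.

Key step: step 5

Assumption: the lactol is used as its mixture of C2 epimers, since both ionise to the same cation; the starting salicylaldehyde and 2,6-dimethoxyphenol are taken as catalogue compounds.

**Route**

Step 1
Reactants: 1 5-allyl-2-hydroxy-3-methoxybenzaldehyde; 2 methyl (S)-lactate
Product: 3 methyl (2R)-2-(4-allyl-2-formyl-6-methoxyphenoxy)propanoate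
Conditions: PPh3, DIAD, THF, 0 °C → rt
Reagents that add atoms: none
Why: Mitsunobu etherification, in which the acidic salicylaldehyde-type phenol displaces the activated lactate oxygen by SN2 with inversion, so (S)-2 should give the (R)-aryloxypropanoate that becomes C3 of the target, and the only phenolic oxygen of 1 is by construction the one para to the allyl group and flanked by OMe.

Step 2
Reactants: 3 methyl (2R)-2-(4-allyl-2-formyl-6-methoxyphenoxy)propanoate
Product: 5 methyl (2R)-2-(4-allyl-2-hydroxy-6-methoxyphenoxy)propanoate, via aryl formate 4 (not isolated)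
Conditions: 30% aq H2O2 (1.5 equiv), cat. H2SO4, MeOH, rt
Reagents that add atoms: hydrogen peroxide, OO
Why: Acid-catalysed Baeyer–Villiger (Dakin-type) oxidation, in which the hydroperoxy hemiacetal of the electron-rich ortho-alkoxybenzaldehyde rearranges with aryl migration to formate 4, which methanol cleaves in the flask, while dilute hydrogen peroxide without a peracid should leave the terminal alkene and the C3 stereocentre untouched.

Step 3
Reactants: 5 methyl (2R)-2-(4-allyl-2-hydroxy-6-methoxyphenoxy)propanoate
Product: 6 (3R)-7-allyl-5-methoxy-3-methyl-2,3-dihydro-1,4-benzodioxin-2-one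
Conditions: TsOH·H2O (2 mol%), PhMe, 80 °C, 5 Å MS (removal of MeOH)
Reagents that add atoms: none
Why: Acid-catalysed intramolecular transesterification (lactonisation) of the phenol onto the neighbouring aryloxypropanoate should close the six-membered aryl lactone once methanol is removed, and the non-basic conditions should not touch the stereocentre α to the carbonyl.

Step 4
Reactants: 6 (3R)-7-allyl-5-methoxy-3-methyl-2,3-dihydro-1,4-benzodioxin-2-one
Product: 7 (3R)-7-allyl-5-methoxy-3-methyl-2,3-dihydro-1,4-benzodioxin-2-ol (mixture of C2 epimers)
Conditions: DIBAL-H (1.1 equiv), CH2Cl2, −78 °C; Rochelle salt work-up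
Reagents that add atoms: none
Why: Partial reduction of a lactone to its lactol with DIBAL-H, as known for dihydrocoumarins, should stop at the aluminium hemiacetal, which is stable at −78 °C until work-up, while the allyl group, the aryl ethers and C3 are not affected.

Step 5
Reactants: 7 (3R)-7-allyl-5-methoxy-3-methyl-2,3-dihydro-1,4-benzodioxin-2-ol; 8 2,6-dimethoxyphenol
Product: 10 4-[(2R,3R)-7-allyl-5-methoxy-3-methyl-2,3-dihydro-1,4-benzodioxin-2-yl]-2,6-dimethoxyphenol, via oxocarbenium ion 9 (not isolated)
Conditions: 8 (1.5 equiv), BF3·OEt2 (0.3 equiv), 4 Å MS, CH2Cl2, −40 → 0 °C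
Reagents that add atoms: none
Why: The acid ionises the anomeric C2–OH of 7 (both epimers alike) to the O1-stabilised cyclic oxocarbenium ion 9, which C4 of 8 captures in an electrophilic aromatic substitution; loss of the proton from the arenium ion gives 10 and water. The closest known reaction type is the Friedel–Crafts C-arylation of lactols and glycosyl donors by phenols (aryl C-glycoside formation, 2-arylation of 2-chromanols). The step closes no ring, since the dioxane ring comes intact from 6; if the ring-opened aldehyde tautomer of 7 reacts first, the resulting para-hydroxybenzyl cation should reclose the same ring by 6-exo attack of the phenolic O1. The new stereocentre C2 is controlled by the C3 methyl group, anti to which the arene should add to give the trans 2R,3R ring, and because 10 is a cyclic para-hydroxybenzyl aryl ether a cis isomer can re-ionise at C2–O1 under the acid and reclose to the more stable trans isomer. The step needs para (C4) regioselectivity on 8, mono-arylation and an untouched allyl group: the OH of 8 directs para while both of its ortho positions carry OMe, O-attack gives a labile mixed acetal that returns to 9, and the terminal alkene and the trioxygenated benzodioxane ring are much weaker nucleophiles than the free phenol at −40 to 0 °C.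

**Compound list**

1 | 5-allyl-2-hydroxy-3-methoxybenzaldehyde | C=CCc1cc(OC)c(O)c(C=O)c1 | starting material
2 | methyl (S)-lactate, methyl (2S)-2-hydroxypropanoate | C[C@H](O)C(=O)OC | starting material
3 | methyl (2R)-2-(4-allyl-2-formyl-6-methoxyphenoxy)propanoate | C=CCc1cc(OC)c(O[C@H](C)C(=O)OC)c(C=O)c1 | intermediate
4 | aryl formate, methyl (2R)-2-[4-allyl-2-(formyloxy)-6-methoxyphenoxy]propanoate (formed in the flask in step 2) | C=CCc1cc(OC)c(O[C@H](C)C(=O)OC)c(OC=O)c1 | intermediate
5 | methyl (2R)-2-(4-allyl-2-hydroxy-6-methoxyphenoxy)propanoate | C=CCc1cc(OC)c(O[C@H](C)C(=O)OC)c(O)c1 | intermediate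
6 | (3R)-7-allyl-5-methoxy-3-methyl-2,3-dihydro-1,4-benzodioxin-2-one | C=CCc1cc(OC)c2c(c1)OC(=O)[C@@H](C)O2 | intermediate
7 | (3R)-7-allyl-5-methoxy-3-methyl-2,3-dihydro-1,4-benzodioxin-2-ol, mixture of C2 epimers | C=CCc1cc(OC)c2c(c1)OC(O)[C@@H](C)O2 | intermediate
8 | 2,6-dimethoxyphenol | COc1cccc(OC)c1O | starting material
9 | oxocarbenium ion, (3R)-7-allyl-5-methoxy-3-methyl-3H-1,4-benzodioxin-1-ium (formed in the flask in step 5) | C=CCc1cc(OC)c2c(c1)[O+]=C[C@@H](C)O2 | intermediate
10 | 4-[(2R,3R)-7-allyl-5-methoxy-3-methyl-2,3-dihydro-1,4-benzodioxin-2-yl]-2,6-dimethoxyphenol (trans) | C=CCc1cc(OC)c2c(c1)O[C@H](c1cc(OC)c(O)c(OC)c1)[C@@H](C)O2 | target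

**Count**

Total steps: 5. Longest linear sequence: 5 steps (1 → 3 → 5 → 6 → 7 → 10); 2 and 8 are bought.

**Steps most likely to fail**

Step 5. Three processes may go wrong:
- Proton loss from the oxocarbenium ion at C3 would give the achiral 1,4-benzodioxine enol ether, and its re-protonation would erode the C3 configuration.
- The phenol may attack through its OMe-flanked C3, or a second arylation may follow re-ionisation of the benzylic C2–O1 bond.
- The facial selectivity at C2 may be poor if the equilibration to the trans ring does not take place.

The fallback sets out from 7 and comes back at 10, and makes the same bond by carbonyl addition under basic conditions instead of cation capture. Purchased 4-bromo-2,6-dimethoxyphenol is protected (MOMCl, iPr2NEt, CH2Cl2) as 5-bromo-1,3-dimethoxy-2-(methoxymethoxy)benzene F1 and converted (Mg, THF) into [3,5-dimethoxy-4-(methoxymethoxy)phenyl]magnesium bromide F2. An excess of F2 (about 3 equiv, THF, −78 → 0 °C) deprotonates 7, whose magnesium salt opens to the α-aryloxy aldehyde, and adds to it to give (2R)-2-(4-allyl-2-hydroxy-6-methoxyphenoxy)-1-[3,5-dimethoxy-4-(methoxymethoxy)phenyl]propan-1-ol F3 as a mixture of carbinol epimers. Acid (cat. TsOH, CH2Cl2–MeOH 10:1, rt) then removes the MOM group and ionises the benzylic alcohol to the para-hydroxybenzyl cation (quinone methide), which the ortho phenol should capture in a 6-exo closure that settles on the more stable trans ring of 10.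

Step 2. The peroxide may attack the wrong site, either the allyl double bond or the electron-rich phenol product, and hydride may migrate instead of aryl, which would give the benzoic acid. The fallback sets out from 2 and rejoins the route at 6; it installs the allyl group only after the oxidation.
- Purchased 5-bromo-2-hydroxy-3-methoxybenzaldehyde takes the place of 1, and Mitsunobu coupling with 2 (PPh3, DIAD, THF) should give methyl (2R)-2-(4-bromo-2-formyl-6-methoxyphenoxy)propanoate F4.
- With no alkene present, the standard peracid Baeyer–Villiger oxidation (mCPBA, CH2Cl2) should give methyl (2R)-2-[4-bromo-2-(formyloxy)-6-methoxyphenoxy]propanoate F5.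
- Methanolysis (cat. HCl, MeOH) should give methyl (2R)-2-(4-bromo-2-hydroxy-6-methoxyphenoxy)propanoate F6.
- Lactonisation as in step 3 should give (3R)-7-bromo-5-methoxy-3-methyl-2,3-dihydro-1,4-benzodioxin-2-one F7.
- Stille allylation of F7 (allyltributylstannane, Pd(PPh3)4, PhMe, 100 °C) should then deliver 6.

Step 4. The aluminium hemiacetal may collapse with loss of the aryloxide, and the freed aldehyde would then be reduced further to the diol. The fallback sets out from 6 and returns at 7; it fixes the aldehyde oxidation level through a chelated N-methoxy-N-methylamide. Aminolysis of the aryl lactone (MeNHOMe·HCl, iPrMgCl, THF, −20 °C) should give (2R)-2-(4-allyl-2-hydroxy-6-methoxyphenoxy)-N-methoxy-N-methylpropanamide F8. Its reduction with LiAlH4 (THF, −78 → 0 °C, one extra hydride for the phenol) should stop at the chelated hemiaminal, and work-up releases the aldehyde, which closes to 7.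

**Further compounds**

F1 | step 5 | 5-bromo-1,3-dimethoxy-2-(methoxymethoxy)benzene | COCOc1c(OC)cc(Br)cc1OC
F2 | step 5 | [3,5-dimethoxy-4-(methoxymethoxy)phenyl]magnesium bromide | COCOc1c(OC)cc([Mg]Br)cc1OC
F3 | step 5 | (2R)-2-(4-allyl-2-hydroxy-6-methoxyphenoxy)-1-[3,5-dimethoxy-4-(methoxymethoxy)phenyl]propan-1-ol, mixture of C1 epimers | C=CCc1cc(OC)c(O[C@H](C)C(O)c2cc(OC)c(OCOC)c(OC)c2)c(O)c1
F4 | step 2 | methyl (2R)-2-(4-bromo-2-formyl-6-methoxyphenoxy)propanoate | O=Cc1cc(Br)cc(OC)c1O[C@H](C)C(=O)OC
F5 | step 2 | methyl (2R)-2-[4-bromo-2-(formyloxy)-6-methoxyphenoxy]propanoate | O=COc1cc(Br)cc(OC)c1O[C@H](C)C(=O)OC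
F6 | step 2 | methyl (2R)-2-(4-bromo-2-hydroxy-6-methoxyphenoxy)propanoate | Oc1cc(Br)cc(OC)c1O[C@H](C)C(=O)OC
F7 | step 2 | (3R)-7-bromo-5-methoxy-3-methyl-2,3-dihydro-1,4-benzodioxin-2-one | Brc1cc(OC)c2c(c1)OC(=O)[C@@H](C)O2
F8 | step 4 | (2R)-2-(4-allyl-2-hydroxy-6-methoxyphenoxy)-N-methoxy-N-methylpropanamide | C=CCc1cc(OC)c(O[C@H](C)C(=O)N(C)OC)c(O)c1
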